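The cyclopentane (C-1, C-2, C-3, C-3a, C-8a; azulene numbering) is closed last, onto a finished seven-membered ring. The step exploits the aldol relationship C-3(OH)/C-3a/C-4(O) and the fact that both methyl-bearing ring carbons, C-6 and C-8a, lie β to C-4: with C-4 as ketone the carbocycle is the C2v-symmetric 3,6-dimethylcyclohepta-2,6-dienone. One operation, copper-catalysed enantioselective conjugate addition of the zinc homoenolate of ethyl isopropyl ketone and aldol closure of the resulting enolate, forms C-1–C-8a and C-3–C-3a, the ring and three stereocentres. The precursors are this achiral dienone and 1-isopropylcyclopropanol. Dehydrogenation, α-epoxidation, SmI2 reduction and two esterifications finish the target.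

Key step: step 4

Remark: compounds 1, 6, 15 and 20 are taken as catalogue compounds; locants follow azulene numbering (C-3 carbinol, C-3a/C-8a ring fusion, C-4 aroyloxy carbon, C-8 angeloyloxy carbon).

Step 1
Reactants: 1 3-methylcyclohept-2-en-1-one
Product: 3 3-methylcyclohepta-2,6-dien-1-one, via selenide 2 (not isolated)
Conditions: LDA, THF, −78 °C; PhSeBr; then H2O2, pyridine, CH2Cl2, 0 °C to rt
Reagents that add atoms: none
Why: Kinetic deprotonation of the enone at C-7 (α′), selenenylation and selenoxide syn-elimination (selenoxide elimination) install the second, unsubstituted enone without creating a stereocentre.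

Step 2
Reactants: 3 3-methylcyclohepta-2,6-dien-1-one
Product: 5 3,6-dimethylcyclohepta-2,6-dien-1-one, via selenide 4 (not isolated)
Conditions: MeMgBr, CuBr·SMe2 (10 mol %), THF, −40 °C; PhSeBr, −78 °C; then H2O2, pyridine, CH2Cl2, 0 °C
Reagents that add atoms: methylmagnesium bromide, C[Mg]Br
Why: Copper-catalysed conjugate addition of the methyl Grignard reagent goes to the unsubstituted β-carbon C-6 (the methyl-bearing C-3 terminus is much less reactive), and selenenylation of the magnesium enolate followed by selenoxide syn-elimination toward the C-6 hydrogen restores the enone, so that the achiral C2v-symmetric dienone results.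

Step 3
Reactants: 6 methyl 2-methylpropanoate
Product: 7 1-(propan-2-yl)cyclopropan-1-ol
Conditions: EtMgBr (2.2 equiv), Ti(Oi-Pr)4 (20 mol %), Et2O, 0 °C to rt; cold dilute HCl
Reagents that add atoms: ethylmagnesium bromide, CC[Mg]Br
Why: Kulinkovich reaction, in which the titanacyclopropane formed from EtMgBr and Ti(Oi-Pr)4 adds twice to the ester carbonyl to give the achiral 1-substituted cyclopropanol.

Step 4
Reactants: 5 3,6-dimethylcyclohepta-2,6-dien-1-one; 7 1-(propan-2-yl)cyclopropan-1-ol
Product: 10 (3R,3aR,8aS)-3-hydroxy-6,8a-dimethyl-3-(propan-2-yl)-2,3,3a,7,8,8a-hexahydroazulen-4(1H)-one, via zinc bis-homoenolate 8 (not isolated), via zinc enolate 9 (not isolated)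
Conditions: 7 (2 equiv), Et2Zn (1 equiv), PhMe, 0 °C to rt; then 5, CuOTf (10 mol %), chiral sulfonate-NHC ligand (10 mol %, enantiomer giving (S)-9), −30 °C to rt; then t-BuOK (0.3 equiv), t-BuOH, 0 °C; aq. NH4Cl
Reagents that add atoms: none
Why: Proposed new method: zinc bis-homoenolate 8 (the ring-opened zinc cyclopropoxide) transmetalates to a chiral NHC–copper(I) alkyl, which adds 1,4 to one of the two homotopic enone halves of C2v-symmetric 5 and so sets the quaternary C-8a, and the zinc enolate 9 that results then attacks the isopropyl ketone unmasked three atoms away. The closest known reaction types are the Cu-catalysed conjugate addition of zinc homoenolates to enones, the NHC–Cu-catalysed addition of dialkylzincs to β-substituted cycloheptenones that makes quaternary centres, and tandem conjugate addition–aldol cyclisations of keto-enones; new here is their union on a cross-conjugated dienone with a ketone homoenolate. The cyclopentane closes by a 5-(enolexo)-exo-trig aldol addition (C-3a onto C-3). C-8a is controlled by the catalyst, whereas C-3 and C-3a are set under thermodynamic control, since the aldolate is reversible with t-BuOK and C-3a is epimerisable, and the trans-fused isomer with i-Pr anti to the angular methyl (OH syn to it) avoids both a 1,3-diaxial CH3/i-Pr contact and a cis i-Pr/C-4 contact. The step needs 1,4- rather than 1,2-addition (soft organocopper, and zinc alkyls spare ketones), one site out of two (equivalent by symmetry, so only facial selectivity matters) and a single addition (one transferable alkyl per dienone at low temperature).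

Step 5
Reactants: 10 (3R,3aR,8aS)-3-hydroxy-6,8a-dimethyl-3-(propan-2-yl)-2,3,3a,7,8,8a-hexahydroazulen-4(1H)-one
Product: 11 (3R,3aR,8aR)-3-hydroxy-6,8a-dimethyl-3-(propan-2-yl)-2,3,3a,8a-tetrahydroazulen-4(1H)-one
Conditions: chloranil (1.3 equiv), t-BuOH, reflux
Reagents that add atoms: none
Why: Quinone dehydrogenation of the β,β-disubstituted enone through its ring dienol (hydride abstraction at C-8) gives the linear 5,7-dien-4-one, the only direction open because C-8a is quaternary; no stereocentre is touched.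

Step 6
Reactants: 11 (3R,3aR,8aR)-3-hydroxy-6,8a-dimethyl-3-(propan-2-yl)-2,3,3a,8a-tetrahydroazulen-4(1H)-one
Product: 12 (3R,3aR,7R,8S,8aS)-7,8-epoxy-3-hydroxy-6,8a-dimethyl-3-(propan-2-yl)-2,3,3a,7,8,8a-hexahydroazulen-4(1H)-one
Conditions: m-CPBA, NaHCO3, CH2Cl2, 0 °C
Reagents that add atoms: m-chloroperoxybenzoic acid, OOC(=O)c1cccc(Cl)c1
Why: Prilezhaev epoxidation attacks the γ,δ-double bond C-7=C-8, the more electron-rich alkene of the dienone, from the α-face anti to the pseudo-axial methyl group on the adjacent C-8a, which sets C-8 (and the transient C-7).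

Step 7
Reactants: 12 (3R,3aR,7R,8S,8aS)-7,8-epoxy-3-hydroxy-6,8a-dimethyl-3-(propan-2-yl)-2,3,3a,7,8,8a-hexahydroazulen-4(1H)-one
Product: 14 (3R,3aS,4S,8R,8aS)-6,8a-dimethyl-3-(propan-2-yl)-1,2,3,3a,4,5,8,8a-octahydroazulene-3,4,8-triol, via hydroxy enone 13 (not isolated)
Conditions: SmI2 (5 equiv), THF–MeOH, −78 to 0 °C
Reagents that add atoms: none
Why: Samarium diiodide reduction of the vinylogous epoxy ketone cleaves the C-7–O bond and, after α-protonation of the samarium dienolate, leaves the C-8 carbinol and the C-6=C-7 alkene, and the same reagent then reduces the β-hydroxy ketone through the Sm(III) chelate with the C-3 oxygen to the 1,3-anti diol, which sets C-4 with its oxygen α.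

Step 8
Reactants: 14 (3R,3aS,4S,8R,8aS)-6,8a-dimethyl-3-(propan-2-yl)-1,2,3,3a,4,5,8,8a-octahydroazulene-3,4,8-triol; 15 angelic acid
Product: 19 (3R,3aS,4S,8R,8aS)-3,4-dihydroxy-6,8a-dimethyl-3-(propan-2-yl)-1,2,3,3a,4,5,8,8a-octahydroazulen-8-yl (2Z)-2-methylbut-2-enoate, via mixed anhydride 16 (not isolated), via boronate 17 (not isolated), via acylated boronate 18 (not isolated)
Conditions: 15, 2,4,6-Cl3C6H2COCl, Et3N, PhMe, rt; separately 14, PhB(OH)2, 4 Å MS, PhMe, rt; combine, 75 °C; aq. sorbitol/Na2CO3 work-up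
Reagents that add atoms: none
Why: A transient cyclic phenylboronate ties up the 3,4-diol so that the Yamaguchi-type mixed-anhydride esterification, run without DMAP to keep the Z-geometry, acylates only the hindered allylic C-8 hydroxyl, and the boronate falls off on aqueous work-up; no stereocentre changes.

Step 9
Reactants: 19 (3R,3aS,4S,8R,8aS)-3,4-dihydroxy-6,8a-dimethyl-3-(propan-2-yl)-1,2,3,3a,4,5,8,8a-octahydroazulen-8-yl (2Z)-2-methylbut-2-enoate; 20 4-[(tert-butyldimethylsilyl)oxy]benzoic acid
Product: 21 (3R,3aS,4S,8R,8aS)-4-({4-[(tert-butyldimethylsilyl)oxy]benzoyl}oxy)-3-hydroxy-6,8a-dimethyl-3-(propan-2-yl)-1,2,3,3a,4,5,8,8a-octahydroazulen-8-yl (2Z)-2-methylbut-2-enoate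
Conditions: DCC, DMAP (cat.), CH2Cl2, rt
Reagents that add atoms: none
Why: Steglich esterification acylates the only remaining secondary hydroxyl at C-4 with retention, while the tertiary C-3 hydroxyl is too hindered to react.

Step 10
Reactants: 21 (3R,3aS,4S,8R,8aS)-4-({4-[(tert-butyldimethylsilyl)oxy]benzoyl}oxy)-3-hydroxy-6,8a-dimethyl-3-(propan-2-yl)-1,2,3,3a,4,5,8,8a-octahydroazulen-8-yl (2Z)-2-methylbut-2-enoate
Product: 22 (3R,3aS,4S,8R,8aS)-3-hydroxy-4-[(4-hydroxybenzoyl)oxy]-6,8a-dimethyl-3-(propan-2-yl)-1,2,3,3a,4,5,8,8a-octahydroazulen-8-yl (2Z)-2-methylbut-2-enoate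
Conditions: HF·pyridine, pyridine, THF, 0 °C
Reagents that add atoms: none
Why: Fluoride-mediated cleavage of the aryl silyl ether under buffered HF·pyridine conditions frees the phenol without touching the two esters, the Z-enoate geometry or the tertiary alcohol.

Compound list
1 | 3-methylcyclohept-2-en-1-one | CC1=CC(=O)CCCC1 | starting material
2 | 3-methyl-7-(phenylselanyl)cyclohept-2-en-1-one (racemic, not isolated) | CC1=CC(=O)C([Se]c2ccccc2)CCC1 | intermediate
3 | 3-methylcyclohepta-2,6-dien-1-one | CC1=CC(=O)C=CCC1 | intermediate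
4 | 3,6-dimethyl-7-(phenylselanyl)cyclohept-2-en-1-one (racemic, not isolated) | CC1=CC(=O)C([Se]c2ccccc2)C(C)CC1 | intermediate
5 | 3,6-dimethylcyclohepta-2,6-dien-1-one (achiral, C2v-symmetric) | CC1=CC(=O)C=C(C)CC1 | intermediate
6 | methyl 2-methylpropanoate | COC(=O)C(C)C | starting material
7 | 1-(propan-2-yl)cyclopropan-1-ol | CC(C)C1(O)CC1 | intermediate
8 | bis(4-methyl-3-oxopentyl)zinc (not isolated) | CC(C)C(=O)CC[Zn]CCC(=O)C(C)C | intermediate
9 | (4-methyl-3-oxopentyl)zinc (3S)-3,6-dimethyl-3-(4-methyl-3-oxopentyl)cyclohepta-1,6-dien-1-olate (not isolated) | CC(C)C(=O)CC[Zn]OC1=C[C@](C)(CCC(=O)C(C)C)CCC(C)=C1 | intermediate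
10 | (3R,3aR,8aS)-3-hydroxy-6,8a-dimethyl-3-(propan-2-yl)-2,3,3a,7,8,8a-hexahydroazulen-4(1H)-one (trans-fused; 8a-CH3 and 3-OH β, 3a-H α) | C1CC(C)=CC(=O)[C@@H]2[C@]1(C)CC[C@@]2(O)C(C)C | intermediate
11 | (3R,3aR,8aR)-3-hydroxy-6,8a-dimethyl-3-(propan-2-yl)-2,3,3a,8a-tetrahydroazulen-4(1H)-one | C1=CC(C)=CC(=O)[C@@H]2[C@]1(C)CC[C@@]2(O)C(C)C | intermediate
12 | (3R,3aR,7R,8S,8aS)-7,8-epoxy-3-hydroxy-6,8a-dimethyl-3-(propan-2-yl)-2,3,3a,7,8,8a-hexahydroazulen-4(1H)-one (α-epoxide, anti to the angular methyl) | O1[C@@H]2[C@H]1C(C)=CC(=O)[C@@H]3[C@]2(C)CC[C@@]3(O)C(C)C | intermediate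
13 | (3R,3aR,8R,8aS)-3,8-dihydroxy-6,8a-dimethyl-3-(propan-2-yl)-2,3,3a,5,8,8a-hexahydroazulen-4(1H)-one (not isolated) | O[C@@H]1C=C(C)CC(=O)[C@@H]2[C@]1(C)CC[C@@]2(O)C(C)C | intermediate
14 | (3R,3aS,4S,8R,8aS)-6,8a-dimethyl-3-(propan-2-yl)-1,2,3,3a,4,5,8,8a-octahydroazulene-3,4,8-triol | O[C@@H]1C=C(C)C[C@H](O)[C@@H]2[C@]1(C)CC[C@@]2(O)C(C)C | intermediate
15 | angelic acid, (2Z)-2-methylbut-2-enoic acid | C/C=C(/C)C(=O)O | starting material
16 | (2Z)-2-methylbut-2-enoic 2,4,6-trichlorobenzoic anhydride (not isolated) | C/C=C(/C)C(=O)OC(=O)c1c(Cl)cc(Cl)cc1Cl | intermediate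
17 | cyclic 3,4-O-phenylboronate of triol 14, 8-OH free (not isolated) | O[C@@H]1C=C(C)C[C@H](O3)[C@@H]2[C@]1(C)CC[C@@]2(OB3c4ccccc4)C(C)C | intermediate
18 | 8-O-angeloyl derivative of boronate 17 (not isolated) | C/C=C(/C)C(=O)O[C@@H]1C=C(C)C[C@H](O3)[C@@H]2[C@]1(C)CC[C@@]2(OB3c4ccccc4)C(C)C | intermediate
19 | (3R,3aS,4S,8R,8aS)-3,4-dihydroxy-6,8a-dimethyl-3-(propan-2-yl)-1,2,3,3a,4,5,8,8a-octahydroazulen-8-yl (2Z)-2-methylbut-2-enoate | C/C=C(/C)C(=O)O[C@@H]1C=C(C)C[C@H](O)[C@@H]2[C@]1(C)CC[C@@]2(O)C(C)C | intermediate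
20 | 4-[(tert-butyldimethylsilyl)oxy]benzoic acid | CC(C)(C)[Si](C)(C)Oc1ccc(cc1)C(=O)O | starting material
21 | (3R,3aS,4S,8R,8aS)-4-({4-[(tert-butyldimethylsilyl)oxy]benzoyl}oxy)-3-hydroxy-6,8a-dimethyl-3-(propan-2-yl)-1,2,3,3a,4,5,8,8a-octahydroazulen-8-yl (2Z)-2-methylbut-2-enoate | C/C=C(/C)C(=O)O[C@@H]1C=C(C)C[C@H](OC(=O)c2ccc(O[Si](C)(C)C(C)(C)C)cc2)[C@@H]2[C@]1(C)CC[C@@]2(O)C(C)C | intermediate
22 | (3R,3aS,4S,8R,8aS)-3-hydroxy-4-[(4-hydroxybenzoyl)oxy]-6,8a-dimethyl-3-(propan-2-yl)-1,2,3,3a,4,5,8,8a-octahydroazulen-8-yl (2Z)-2-methylbut-2-enoate | C/C=C(/C)C(=O)O[C@@H]1C=C(C)C[C@H](OC(=O)c2ccc(O)cc2)[C@@H]2[C@]1(C)CC[C@@]2(O)C(C)C | target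

Total step count: 10. Longest linear sequence: 9 steps (steps 1, 2, 4, 5, 6, 7, 8, 9, 10 from 1); step 3 is a one-step side branch.

Steps most likely to fail

Step 4 (Proposed new method). The chelated ketone homoenolate may transfer too slowly to the β,β-disubstituted carbon, facial selectivity of the catalyst may be low, or the aldolate may stay as a cis-fused isomer or dehydrate during equilibration. The fallback sets out from 5 and returns at 10 with known chemistry only. 4-Methylpent-1-en-3-one is converted with TMSBr and ethylene glycol into the bromo ketal 2-(2-bromoethyl)-2-(propan-2-yl)-1,3-dioxolane F1. Its Grignard reagent is added to 5 under chiral NHC–copper catalysis (asymmetric conjugate addition forming the quaternary centre) and the magnesium enolate is trapped with TMSCl as the silyl dienol ether F2. NBS should give the α-bromo ketone F3, and aqueous acid removes the dioxolane to give the bromo diketone F4. SmI2 at −78 °C then generates the samarium enolate regiospecifically for a Reformatsky-type aldol closure, followed by the same alkoxide equilibration, to reach 10.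

Step 5. The β-ketol may dehydrate or undergo retro-aldol cleavage under the hot quinone conditions, or dehydrogenation may run through the exocyclic (methyl) dienol. The fallback sets out from 10 and returns at 11. TMSOTf/Et3N converts the enone into the ring dienyl silyl ether and silylates the tertiary alcohol, giving the bis-silyl dienol ether F5. Saegusa oxidation with Pd(OAc)2 should give the O-silylated dienone F6, and citric acid in methanol removes the silyl ether.

Step 7. Facial control at C-4 may be lost in the samarium ketone reduction, or the β,γ-enone may move into conjugation before it is reduced. The fallback sets out from 12 and returns at 14. The ketone is reduced first, while the C-3 hydroxyl is the only one present, by Evans–Saksena reduction (Me4NBH(OAc)3, MeCN–AcOH, −40 °C), which delivers hydride intramolecularly and should give the epoxy diol F7. SmI2 in THF–MeOH then reduces the vinyl epoxide to the allylic alcohol.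

Further compounds
F1 | step 4 | 2-(2-bromoethyl)-2-(propan-2-yl)-1,3-dioxolane | CC(C)C1(CCBr)OCCO1
F2 | step 4 | trimethyl({(3S)-3,6-dimethyl-3-{2-[2-(propan-2-yl)-1,3-dioxolan-2-yl]ethyl}cyclohepta-1,6-dien-1-yl}oxy)silane | C[Si](C)(C)OC1=C[C@](C)(CCC2(C(C)C)OCCO2)CCC(C)=C1
F3 | step 4 | (6S)-7-bromo-3,6-dimethyl-6-{2-[2-(propan-2-yl)-1,3-dioxolan-2-yl]ethyl}cyclohept-2-en-1-one (C-7 epimers) | O=C1C(Br)[C@](C)(CCC2(C(C)C)OCCO2)CCC(C)=C1
F4 | step 4 | (6S)-7-bromo-3,6-dimethyl-6-(4-methyl-3-oxopentyl)cyclohept-2-en-1-one (C-7 epimers) | O=C1C(Br)[C@](C)(CCC(=O)C(C)C)CCC(C)=C1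
F5 | step 5 | bis(trimethylsilyl) derivative of 10: 4-silyloxy-4,6-diene with 3-O-trimethylsilyl ether | C1C=C(C)C=C(O[Si](C)(C)C)[C@@H]2[C@]1(C)CC[C@@]2(O[Si](C)(C)C)C(C)C
F6 | step 5 | 3-O-trimethylsilyl ether of dienone 11 | C1=CC(C)=CC(=O)[C@@H]2[C@]1(C)CC[C@@]2(O[Si](C)(C)C)C(C)C
F7 | step 7 | (3R,3aS,4S,7R,8S,8aS)-7,8-epoxy-6,8a-dimethyl-3-(propan-2-yl)-1,2,3,3a,4,7,8,8a-octahydroazulene-3,4-diol | O1[C@@H]2[C@H]1C(C)=C[C@H](O)[C@@H]3[C@]2(C)CC[C@@]3(O)C(C)C
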